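Start from the ceiling.

| flask | Q | Z | temperature | remark | time |
|---|---|---|---|---|---|
| ash | 1.5 M | 0.50 equiv | 0 °C | run made earlier |  |
| cedar | 1.7 M | 0.50 equiv | 15 °C | run made earlier |  |
| Friday's | 1.2 M | 0.500 equiv | 25 °C |  | 8.0 min |
| Monday's | 2.0 M | 0.500 equiv | 5 °C |  | 8.0 min |

| run | time / min | G / % | Q / % |
|---|---|---|---|
| ash | 0.667 | 0.6 | 99.5 |
| ash | 2.00 | 2.5 | 97.6 |
| ash | 4.00 | 5.8 | 93.3 |
| ash | 6.00 | 9.1 | 89.7 |
| ash | 8.00 | 12.6 | 86.5 |
| cedar | 0.417 | 0.6 | 99.7 |
| cedar | 0.833 | 1.2 | 99.3 |
| cedar | 1.50 | 3.7 | 96.3 |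
| cedar | 2.50 | 6.3 | 92.5 |
| cedar | 5.00 | 16.8 | 82.0 |

(scatter of a reading: 0.3 percentage points)

- the winner by amount of G, in percent of the Q charged; "neither" if no more than 2 percentage points parts them (Friday's / Monday's / neither)
- how much G is there at the end, in percent of the Q charged: Friday's
- how much G is there at the end, in percent of the Q charged: Monday's

- Z is a solid; its amount is given per volume of the solution
- candidate steps: D + L -> E; X <-> L; D + X -> G; Q <-> X; Z <-> D
- at the start none of Z is in solution
- where the amount of Q changes, what is given in equivalents or mol% on it follows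

Each G takes one D, and so does each E, so Z, at 0.500 equiv, is the limiting reagent and G has its upper bound, shared with E, at 50.0% of the Q charged.

Now read the late slopes of G: 0.0170 /min in the ash run and 0.0420 /min in the cedar run. Divide each by its charge of Z in M:

ash 0.0227 /M/min, cedar 0.0494 /M/min

Carry that ratio, degree by degree, to each new temperature:

Friday's 0.0831 /M/min, Monday's 0.0294 /M/min

Multiply by [Q] at the start. You get the closing rate, the part of the gap to the ceiling that G closes per minute, a pseudo-first-order constant:

Friday's 0.0997 /min, Monday's 0.0588 /min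

For the high end, let the gap stay as it was at the start, so G = ceiling × rate × time:

Friday's 39.9%, Monday's 23.5%

For the low end, let the gap shrink and take off the lag, read on the cedar slope as 1.00 min. So G = ceiling × (1 − exp(−rate × (time − lag))):

Friday's 25.1%, Monday's 16.9%

Friday's low end stands above Monday's high end, so you back Friday's.

The forecast backs it too: “Friday's clearly wins”. Its 40% for Friday's sits at my high end. Its 15% for Monday's sits below my low end.

Friday's gives 28.2% and Monday's 17.9%, so Friday's wins.

    D + L → E (k = 10.0 /M/s, Ea = 35.0 kJ/mol)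
    X ⇌ L (K = 0.150, k = 0.210 /s, Ea = 71.0 kJ/mol, ΔH = −18.0 kJ/mol)
    D + X → G (k = 5.90 /M/s, Ea = 51.0 kJ/mol)
    Q ⇌ X (K = 1.60 × 10⁻⁴, k = 0.00180 /s, Ea = 78.0 kJ/mol, ΔH = −23.0 kJ/mol)
    Z ⇌ D, rate k5*(cs5 - [D]) while solid is left; crystals form when [D] > cs5 (solubility = 0.840 M, k = 0.0100 /s)
    (constants at 5 °C)

In Friday's flask at 8.00 min, D stands at 0.241 M, and the closing rate puts it at 0.299 M. Left until 20 min, Friday's flask reckons at 42.5% by the same rate, and it holds 41.2%.

The earlier runs and the new flask were computed with made-up constants.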